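The runs stem from a simulated flask with made-up constants; scatter was added.

If we want L in this closed, stirred flask, charged with 0.010 M of E under held G, we first ask which givens have to be known well.

all flasks: G 0.38 mM (held)
- south-east: E 0.0050 M; run made earlier
- north: E 0.020 M; run made earlier
- flask: E 0.010 M; time 30 h

| south-east: time / h | south-east: L / % | north: time / h | north: L / % |
|---|---|---|---|
| 1.33 | 4.2 | 1.50 | 4.4 |
| 2.50 | 8.8 | 5.00 | 14.2 |
| 5.00 | 16.7 | 8.00 | 17.9 |
| 10.0 | 27.7 | 12.0 | 21.3 |
| 20.0 | 39.8 | 20.0 | 25.7 |

(standard deviation of a reading: 1 percentage point)

- percent here means E units held: one X counts as two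
- at the start none of J is dissolved
- steps thought possible: E -> Q; 2 E -> X; E + J -> L; J + L -> D; G <-> J

- how much L there is at 30 h, in percent of the E charged
- the change that raises the amount of L at 30 h, in percent of the E charged most ("none" if none brings more than 2 percentage points) (spring / dawn / none)
- amount of L at 30 h, in percent of the E charged, after spring

- spring: doubling the transfer coefficient of G, all else as stated
- dawn: doubling the saturation concentration of G, all else as stated

The charge has to be known well. The south-east run gave 39.8 % of L at 20.0 h, and the north run gave 25.7 % with two doublings more E, so L fell by 7 percentage points per doubling. This charge penalty, the points of L lost per doubling of the E charged at a fixed time, we read as a loss of selectivity.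

Time matters next. The north run gained 4.4 points in its last 8.00 h. Taken as the flask's late pace, that adds 5.5 points over the remaining 10.0 h, less than one doubling of the charge costs. The scatter matters little: it moves the mean of the two readings by 0.71 points, less than either.

The flask lies one doubling above the south-east run and one below the north run, so we take its L at 20.0 h as that mean, 32.8 %. Our correction lifts it to 38.2 % at 30 h.

The forecast is lower, at 37 %, with 41 % after spring, and it chooses dawn: “Doubling saturation doubles J and so the rate of L against the E-loss steps, so dawn wins.”

The flask gives 37.0 %; dawn adds 6.5 points, and spring gives 37.5 %.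

    E → Q (k = 1.63 × 10⁻⁶ s⁻¹)
    2 E → X (k = 9.37 × 10⁻⁴ M⁻¹ s⁻¹)
    E + J → L (k = 0.0313 M⁻¹ s⁻¹)
    J + L → D (k = 0.00706 M⁻¹ s⁻¹)
    G ⇌ J, rate k5*(csat - [J]) (kL = 0.00375 s⁻¹)

At 30.0 h the flask held 37.5 % as X beside 37.0 % as L. Two halvings of the charge, reckoned at 7 points each, put the 37.0 % at 51.0 %; the flask charged with 0.0025 M of E gave, at 30.0 h, 49.6 %.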